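All runs stem from a simulated flask with made-up constants, noise included.

You ask for a quick number on which of the four flasks ends highest in over-reaction product at 10 d, and your hunch is Friday's, with everything together at the start.

| flask | substrate | first nucleophile | second nucleophile | remark | time |
|---|---|---|---|---|---|
| larch | 0.10 M | 0.095 M | 0.20 M | run made earlier |  |
| maple | 0.10 M | 0.095 M | 0.28 M | run made earlier |  |
| cedar | 0.10 M | 0.095 M | 0.44 M | run made earlier |  |
| Friday's | 0.10 M | 0.0950 M | 0.200 M | everything together at the start | 10 d |
| Saturday's | 0.10 M | 0.0950 M (fed, over 4.0 d) | 0.200 M | all else is in the flask from the start; the feed brings no volume worth counting | 10 d |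
| Thursday's | 0.10 M (in portions, 3, over 4.0 d) | 0.0950 M | 0.200 M | first portion at the start, last at 4.0 d | 10 d |
| Tuesday's | 0.10 M (fed, over 4.0 d) | 0.0950 M | 0.200 M | all else is in the flask from the start; the feed brings no volume worth counting | 10 d |

| run | time / d | over-reaction product / % | target / % |
|---|---|---|---|
| larch | 1.25 | 3.1 | 9.7 |
| larch | 2.50 | 5.3 | 13.9 |
| larch | 4.00 | 10.0 | 19.4 |
| larch | 5.00 | 13.6 | 20.2 |
| larch | 6.00 | 17.7 | 21.4 |
| maple | 2.50 | 3.7 | 11.1 |
| maple | 5.00 | 15.4 | 16.1 |
| maple | 8.00 | 25.8 | 14.6 |
| maple | 10.0 | 30.7 | 10.0 |
| maple | 12.0 | 36.0 | 9.3 |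
| cedar | 2.50 | 5.3 | 7.6 |
| cedar | 5.00 | 13.4 | 8.3 |
| cedar | 8.00 | 23.4 | 5.5 |
| cedar | 10.0 | 28.3 | 7.2 |
| cedar | 12.0 | 32.0 | 2.4 |

(standard deviation of a reading: 1 percentage point)

1. the flask that comes out highest in amount of over-reaction product, in percent of the substrate charged, or "all alike" when all lie within 1.5 percentage points (Friday's / Saturday's / Thursday's / Tuesday's / all alike)
2. over-reaction product at the end, in percent of the substrate charged, Friday's
3. over-reaction product at the end, in percent of the substrate charged, Saturday's
4. over-reaction product at the end, in percent of the substrate charged, Thursday's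
5. over-reaction product at the end, in percent of the substrate charged, Tuesday's



Friday's is the larch run carried on, but larch stops at 6.00 d. Let Y be target plus over-reaction product. Summed over the readings at 2.50 d and 5.00 d, Y is 53.0% in larch and 34.6% in cedar. I read this as a competition: substrate goes at one pace, and second nucleophile takes part of what it forms away from first nucleophile. The clock then cancels in the ratio of the two sums, 1.53.

Write the share reaching Y as φ = C/(C + [second nucleophile]). The ratio gives 0.251 M, the crossover concentration, a reading with its scatter. Maple, which I left out, is a test: C predicts 45.0% for its sum, and it reads 46.3%.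

I take C to scale with first nucleophile, which I put at about half its charge on average during Saturday's feed, so φ should fall from 55.7% to 38.6%. Larch's Y at 4.00 d is 29.4%, so Saturday's should lose about 9 percentage points by the end of the feed. Taking maple's last-but-one reading, 30.7%, for Friday's, I commit to 21.7% for Saturday's. The substrate feeds should keep φ but bring substrate in later, so I place Tuesday's and Thursday's between.

The forecast differs in its grounds, slowing the first step, “probably by reversible binding”. It gives Friday's 32.5%, Saturday's 25.5%, Thursday's 26.5% and Tuesday's 25.5%, with Friday's highest.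

The flasks give Friday's 29.2%, Saturday's 20.9%, Thursday's 23.3% and Tuesday's 23.4%, so Friday's is highest.

    second nucleophile + target → over-reaction product (k = 7.29 × 10⁻⁴ M⁻¹ min⁻¹)
    first nucleophile + intermediate → target (k = 5.80 M⁻¹ min⁻¹)
    substrate → intermediate (k = 1.13 × 10⁻⁴ min⁻¹)
    second nucleophile + intermediate → other capture product (k = 1.57 M⁻¹ min⁻¹)

Capture of intermediate by second nucleophile is the largest single effect in the gap between Friday's and Saturday's: taken away, the gap shrinks from 8.3 points to 0.017 points. At 4.00 d, Saturday's Y is 18.3% against my 20.4%. In Saturday's recipe with 0.057 M of first nucleophile, C scaled to that charge puts Y at 29.6%. That flask holds 28.6%, with other capture product at 51.7% and over-reaction product at 15.3%.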